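**Retrosynthetic overview**
1. Target 29 ⇒ triol 28 by a last chemoselective acetylation; 28 ⇒ C9–Ca disconnection into bromohydrin 20 and iodotrienol 27, joined electrochemically (sets C9).
2. 20 ⇒ spiro hydroxy ketone 14: C10–OH by hydroxyl-directed reduction, C9–Br by α-bromination, enal from the isopropenyl group, decanoate on the primary alcohol.
3. 14 ⇒ pentenal 13 by C9–C10 hydroacylation (the cyclopentane is the second and last ring formed); 13 ⇒ enoate 7 by allylation at C6 and directed epoxidation/hydride opening at C5.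
4. 7 ⇒ (S)-carvone (the cyclohexane is bought; its stereocentre sets C1 by trans alkylation and is erased later in the enal).
5. 27 ⇒ propargyl alcohol by carboalumination/prenylation and two Wittig homologations.

Assumption: core locants C1–C10 and side-chain locants Ca–Ci follow the atom order of the target SMILES (C1 = ring CH with the oxypropyl chain, C2 = ring carbon of the enal, C5 = C(CH3)(OH), C6 = spiro carbon, C9 = CH with the side chain, C10 = CHOH, Ca = side-chain carbon on C9, Ce = methyl-bearing alkene carbon); systematic names use their own locants.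

Step 1
Reactants: 1 (S)-(+)-carvone; 2 tert-butyl(3-iodopropoxy)dimethylsilane
Product: 4 (5S,6R)-6-[3-(tert-butyldimethylsilyloxy)propyl]-2-methyl-5-(prop-1-en-2-yl)cyclohex-2-en-1-one, via lithium enolate 3 (not isolated)
Conditions: LiN(i-Pr)2, THF, −78 °C; then 2, DMPU, −78 to −10 °C
Reagents that add atoms: none
Why: Kinetic α′-deprotonation and SN2 alkylation of the cross-conjugated enolate (enolate alkylation); the iodide enters anti to the neighbouring isopropenyl group, so the bought stereocentre fixes core C1 (chain trans to isopropenyl).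

Step 2
Reactants: 4 (5S,6R)-6-[3-(tert-butyldimethylsilyloxy)propyl]-2-methyl-5-(prop-1-en-2-yl)cyclohex-2-en-1-one
Product: 6 (5S,6R)-6-[3-(tert-butyldimethylsilyloxy)propyl]-2-methyl-5-(prop-1-en-2-yl)cyclohex-1-en-1-yl trifluoromethanesulfonate, via lithium enolate 5 (not isolated)
Conditions: LiBH(s-Bu)3, THF, −78 °C; then PhNTf2, −78 to 0 °C
Reagents that add atoms: N-phenylbis(trifluoromethanesulfonimide), O=S(=O)(N(c1ccccc1)S(=O)(=O)C(F)(F)F)C(F)(F)F
Why: Conjugate hydride addition (1,4-reduction) gives the regiodefined tetrasubstituted enolate, which is trapped on oxygen as the enol triflate; no stereocentre is made and C1 and C2 are untouched.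

Step 3
Reactants: 6 (5S,6R)-6-[3-(tert-butyldimethylsilyloxy)propyl]-2-methyl-5-(prop-1-en-2-yl)cyclohex-1-en-1-yl trifluoromethanesulfonate
Product: 7 methyl (5S,6R)-6-[3-(tert-butyldimethylsilyloxy)propyl]-2-methyl-5-(prop-1-en-2-yl)cyclohex-1-ene-1-carboxylate
Conditions: Pd(OAc)2 (5 mol%), dppp, CO (1 atm), MeOH, Et3N, DMF, 60 °C
Reagents that add atoms: carbon monoxide, [C-]#[O+]; methanol, CO
Why: Palladium-catalysed alkoxycarbonylation of an enol triflate (oxidative addition to zerovalent palladium, CO insertion, methanolysis) puts C10 on C6 without touching the stereocentres.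

Step 4
Reactants: 7 methyl (5S,6R)-6-[3-(tert-butyldimethylsilyloxy)propyl]-2-methyl-5-(prop-1-en-2-yl)cyclohex-1-ene-1-carboxylate
Product: 9 methyl (1R,5S,6R)-1-allyl-6-[3-(tert-butyldimethylsilyloxy)propyl]-2-methyl-5-(prop-1-en-2-yl)cyclohex-2-ene-1-carboxylate, via lithium dienolate 8 (not isolated)
Conditions: LiN(i-Pr)2, THF/HMPA, −78 °C; then allyl bromide, −78 to 0 °C
Reagents that add atoms: allyl bromide, C=CCBr
Why: Deconjugative α-alkylation of the ester dienolate formed by γ-deprotonation (enolate alkylation): the C1 chain sits pseudoaxial to avoid A(1,3) strain with the ketene acetal and shields its face, so allyl (C7) enters anti to it and the quaternary C6 is set with the ester carbon (C10) cis to the chain.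

Step 5
Reactants: 9 methyl (1R,5S,6R)-1-allyl-6-[3-(tert-butyldimethylsilyloxy)propyl]-2-methyl-5-(prop-1-en-2-yl)cyclohex-2-ene-1-carboxylate
Product: 10 [(1R,5S,6R)-1-allyl-6-[3-(tert-butyldimethylsilyloxy)propyl]-2-methyl-5-(prop-1-en-2-yl)cyclohex-2-en-1-yl]methanol
Conditions: LiAlH4, THF, 0 to 25 °C
Reagents that add atoms: none
Why: LiAlH4 reduction of the neopentyl ester gives the primary alcohol that directs the next step (ester reduction).

Step 6
Reactants: 10 [(1R,5S,6R)-1-allyl-6-[3-(tert-butyldimethylsilyloxy)propyl]-2-methyl-5-(prop-1-en-2-yl)cyclohex-2-en-1-yl]methanol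
Product: 11 [1-allyl-2,3-epoxy-2-methyl-6-[3-(tert-butyldimethylsilyloxy)propyl]-5-(prop-1-en-2-yl)cyclohexyl]methanol (oxirane oxygen cis to CH2OH)
Conditions: VO(acac)2 (5 mol%), t-BuOOH (1.2 equiv), CH2Cl2, 0 to 25 °C
Reagents that add atoms: tert-butyl hydroperoxide, CC(C)(C)OO
Why: Vanadium-catalysed hydroxyl-directed epoxidation of a homoallylic alcohol delivers oxygen to the trisubstituted C4=C5 alkene on the face of the CH2OH group, so the future C5–O is cis to C10; the terminal and 1,1-disubstituted alkenes react far more slowly.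

Step 7
Reactants: 11 [1-allyl-2,3-epoxy-2-methyl-6-[3-(tert-butyldimethylsilyloxy)propyl]-5-(prop-1-en-2-yl)cyclohexyl]methanol
Product: 12 2-allyl-2-(hydroxymethyl)-1-methyl-3-[3-(tert-butyldimethylsilyloxy)propyl]-4-(prop-1-en-2-yl)cyclohexan-1-ol (OH cis to CH2OH and to the silyloxypropyl chain; allyl cis to methyl)
Conditions: LiAlH4, THF, 0 to 50 °C
Reagents that add atoms: none
Why: SN2 hydride opening of the trisubstituted epoxide at the secondary carbon C4 (trans-diaxial opening) leaves the tertiary alcohol at C5 with the configuration fixed in step 6.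

Step 8
Reactants: 12 2-allyl-2-(hydroxymethyl)-1-methyl-3-[3-(tert-butyldimethylsilyloxy)propyl]-4-(prop-1-en-2-yl)cyclohexan-1-ol
Product: 13 1-allyl-2-hydroxy-2-methyl-6-[3-(tert-butyldimethylsilyloxy)propyl]-5-(prop-1-en-2-yl)cyclohexane-1-carbaldehyde (OH cis to CHO and to the chain)
Conditions: TEMPO (10 mol%), PhI(OAc)2, CH2Cl2, 25 °C
Reagents that add atoms: none
Why: Oxoammonium-catalysed oxidation is selective for the primary alcohol over the tertiary one and gives the 2,2-disubstituted pent-4-enal needed for ring closure (alcohol oxidation).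

Step 9
Reactants: 13 1-allyl-2-hydroxy-2-methyl-6-[3-(tert-butyldimethylsilyloxy)propyl]-5-(prop-1-en-2-yl)cyclohexane-1-carbaldehyde
Product: 14 6-hydroxy-6-methyl-9-(prop-1-en-2-yl)-10-[3-(tert-butyldimethylsilyloxy)propyl]spiro[4.5]decan-1-one (C6 OH cis to C1 and to the C10 chain; isopropenyl trans to the chain)
Conditions: [Rh(nbd)(dppe)]BF4 (5 mol%, pre-activated by H2), acetone, 25 °C
Reagents that add atoms: none
Why: Rhodium-catalysed intramolecular alkene hydroacylation (acyl rhodium hydride, alkene insertion, reductive elimination) turns the pent-4-enal into the cyclopentanone, forming the C9–C10 bond and the spiro ring; no stereocentre is created and the quaternary α-carbon suppresses decarbonylation.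

Step 10
Reactants: 14 6-hydroxy-6-methyl-9-(prop-1-en-2-yl)-10-[3-(tert-butyldimethylsilyloxy)propyl]spiro[4.5]decan-1-one
Product: 15 2-bromo-6-hydroxy-6-methyl-9-(prop-1-en-2-yl)-10-[3-(tert-butyldimethylsilyloxy)propyl]spiro[4.5]decan-1-one (both C2 epimers)
Conditions: pyrrolidone hydrotribromide (1.05 equiv), THF, 0 to 25 °C
Reagents that add atoms: pyrrolidone hydrotribromide, O=C1CCCN1.O=C1CCCN1.O=C1CCCN1.Br.BrBr
Why: Acid-mediated enol bromination; C9 is the only enolisable position and this tribromide complex in THF brominates ketones in preference to alkenes; the C9 configuration does not matter because it is erased in step 20.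

Step 11
Reactants: 15 2-bromo-6-hydroxy-6-methyl-9-(prop-1-en-2-yl)-10-[3-(tert-butyldimethylsilyloxy)propyl]spiro[4.5]decan-1-one
Product: 16 2-bromo-6-methyl-9-(prop-1-en-2-yl)-10-[3-(tert-butyldimethylsilyloxy)propyl]spiro[4.5]decane-1,6-diol (C1 OH anti to C6 OH and on the face of C10; both C2 epimers)
Conditions: Me4NBH(OAc)3, MeCN/AcOH, −20 °C
Reagents that add atoms: none
Why: Evans–Saksena hydroxyl-directed reduction: the C5 alkoxyborohydride delivers hydride intramolecularly to the C5-side face of the C10 carbonyl, giving the 1,3-anti diol with the C10 hydroxyl on the C1 side as in the target.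

Step 12
Reactants: 16 2-bromo-6-methyl-9-(prop-1-en-2-yl)-10-[3-(tert-butyldimethylsilyloxy)propyl]spiro[4.5]decane-1,6-diol
Product: 17 2-[2-bromo-1,6-dihydroxy-6-methyl-10-[3-(tert-butyldimethylsilyloxy)propyl]spiro[4.5]decan-9-yl]prop-2-enal
Conditions: SeO2 (1.2 equiv), 1,4-dioxane/H2O (20:1), 70 °C
Reagents that add atoms: selenium dioxide, O=[Se]=O
Why: Riley allylic oxidation (ene reaction then [2,3]-sigmatropic shift) takes the isopropenyl methyl group to the 2-substituted acrolein; the isopropenyl group is the only alkene left in the molecule.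

Step 13
Reactants: 17 2-[2-bromo-1,6-dihydroxy-6-methyl-10-[3-(tert-butyldimethylsilyloxy)propyl]spiro[4.5]decan-9-yl]prop-2-enal
Product: 19 (2Z)-2-[2-bromo-1,6-dihydroxy-10-(3-hydroxypropyl)-6-methylspiro[4.5]decan-9-ylidene]propanal, via silyl ether enal 18 (not isolated)
Conditions: RhCl3·3H2O (5 mol%), EtOH, 70 °C; then HCl (0.1 M in EtOH), 25 °C
Reagents that add atoms: none
Why: Rhodium hydride alkene isomerisation (conjugate hydrometalation then β-hydride elimination towards C2) moves the double bond into the tetrasubstituted conjugated position under thermodynamic control, which should favour the small formyl group syn to the substituted C1 (A(1,3) strain), and acid-catalysed ethanolysis then removes the primary silyl ether; the carvone-derived C2 stereocentre is erased here after having set C1.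

Step 14
Reactants: 19 (2Z)-2-[2-bromo-1,6-dihydroxy-10-(3-hydroxypropyl)-6-methylspiro[4.5]decan-9-ylidene]propanal
Product: 20 3-[(9Z)-2-bromo-1,6-dihydroxy-6-methyl-9-(1-oxopropan-2-ylidene)spiro[4.5]decan-10-yl]propyl decanoate
Conditions: decanoyl chloride (1.05 equiv), 2,4,6-collidine, CH2Cl2, −40 to 0 °C
Reagents that add atoms: decanoyl chloride, CCCCCCCCCC(Cl)=O
Why: Chemoselective acylation of the primary alcohol in the presence of the hindered secondary and the tertiary alcohol (esterification).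

Step 15
Reactants: 21 prop-2-yn-1-ol
Product: 23 (2E)-2,6-dimethylhepta-2,5-dien-1-ol, via alkenylalane 22 (not isolated)
Conditions: Me3Al (3 equiv), Cp2ZrCl2 (25 mol%), ClCH2CH2Cl, 0 to 25 °C; then prenyl bromide, Pd(PPh3)4 (3 mol%), THF, 25 °C; aq. HCl work-up
Reagents that add atoms: trimethylaluminium, C[Al](C)C; prenyl bromide, CC(C)=CCBr
Why: Negishi zirconium-catalysed syn-carboalumination of the alkyne followed by palladium-catalysed allylation of the alkenylalane with retention gives the E trisubstituted alkene (Ce=Cf) and the skipped diene.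

Step 16
Reactants: 23 (2E)-2,6-dimethylhepta-2,5-dien-1-ol
Product: 24 (2E)-2,6-dimethylhepta-2,5-dienal
Conditions: MnO2 (10 equiv), CH2Cl2, 25 °C
Reagents that add atoms: none
Why: MnO2 oxidises the allylic alcohol to the enal without touching the alkenes (allylic alcohol oxidation).

Step 17
Reactants: 24 (2E)-2,6-dimethylhepta-2,5-dienal
Product: 25 (2E,4E)-4,8-dimethylnona-2,4,7-trienal
Conditions: Ph3P=CHCHO, toluene, 80 °C
Reagents that add atoms: (triphenylphosphoranylidene)acetaldehyde, O=CC=P(c1ccccc1)(c1ccccc1)c1ccccc1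
Why: Wittig olefination with a stabilised ylide gives the E disubstituted alkene (Cc=Cd).

Step 18
Reactants: 25 (2E,4E)-4,8-dimethylnona-2,4,7-trienal
Product: 26 ethyl (2Z,4E,6E)-2-iodo-6,10-dimethylundeca-2,4,6,9-tetraenoate
Conditions: Ph3P=CHCO2Et, N-iodosuccinimide, CH2Cl2, −20 °C; then 25, −20 to 25 °C, dark
Reagents that add atoms: ethyl (triphenylphosphoranylidene)acetate, CCOC(=O)C=P(c1ccccc1)(c1ccccc1)c1ccccc1; N-iodosuccinimide, O=C1CCC(=O)N1I
Why: Wittig olefination with the α-iodo ylide made in the flask gives the Z α-iodo enoate (iodine cis to the dienyl chain), which fixes the Ca=Cb geometry needed later.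

Step 19
Reactants: 26 ethyl (2Z,4E,6E)-2-iodo-6,10-dimethylundeca-2,4,6,9-tetraenoate
Product: 27 (2Z,4E,6E)-2-iodo-6,10-dimethylundeca-2,4,6,9-tetraen-1-ol
Conditions: i-Bu2AlH (2.2 equiv), CH2Cl2, −78 °C, dark
Reagents that add atoms: none
Why: i-Bu2AlH reduces the conjugated ester to the allylic alcohol at low temperature without touching the alkenyl iodide (ester reduction).

Step 20
Reactants: 20 3-[(9Z)-2-bromo-1,6-dihydroxy-6-methyl-9-(1-oxopropan-2-ylidene)spiro[4.5]decan-10-yl]propyl decanoate; 27 (2Z,4E,6E)-2-iodo-6,10-dimethylundeca-2,4,6,9-tetraen-1-ol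
Product: 28 3-[(1R,2R,5S,6S,9Z,10R)-1,6-dihydroxy-2-[(2E,4E,6E)-1-hydroxy-6,10-dimethylundeca-2,4,6,9-tetraen-2-yl]-6-methyl-9-(1-oxopropan-2-ylidene)spiro[4.5]decan-10-yl]propyl decanoate
Conditions: NiBr2(dme) (10 mol%), 4,4′-di-tert-butyl-2,2′-bipyridine (12 mol%), NaI (0.5 equiv), DMA, undivided cell, Mg anode, reticulated vitreous carbon cathode, constant current 3 mA (about 2.5 F/mol), 20 °C, dark
Reagents that add atoms: none
Why: Proposed new method: nickel-electrocatalytic, stereoconvergent cross-electrophile coupling of an unprotected secondary bromohydrin with a geometrically defined 2-iodotrienol; cathodically formed zerovalent nickel inserts into the C–I bond of 27 with retention of the Ca=Cb geometry, monovalent nickel abstracts bromine from C9 of either epimer of 20 to give a planar β-oxido radical, the alkenylnickel species captures this radical on the face anti to the C10 oxygen (held as a bulky magnesium alkoxide by Mg2+ from the anode), and fast reductive elimination from trivalent nickel outruns β-oxygen elimination, so the new C9–Ca bond is trans to the C10 hydroxyl; the closest known reactions are nickel-catalysed electroreductive alkyl halide–alkenyl halide cross-electrophile coupling and the nickel/iodide co-catalysed reductive coupling of epoxides through iodohydrin radicals, neither of them shown for a free halohydrin with a conjugated trienyl iodide.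

Step 21
Reactants: 28 3-[(1R,2R,5S,6S,9Z,10R)-1,6-dihydroxy-2-[(2E,4E,6E)-1-hydroxy-6,10-dimethylundeca-2,4,6,9-tetraen-2-yl]-6-methyl-9-(1-oxopropan-2-ylidene)spiro[4.5]decan-10-yl]propyl decanoate
Product: 29 3-[(1R,2R,5S,6S,9Z,10R)-2-[(2E,4E,6E)-1-acetoxy-6,10-dimethylundeca-2,4,6,9-tetraen-2-yl]-1,6-dihydroxy-6-methyl-9-(1-oxopropan-2-ylidene)spiro[4.5]decan-10-yl]propyl decanoate
Conditions: acetyl chloride (1.1 equiv), 2,4,6-collidine, CH2Cl2, −78 °C
Reagents that add atoms: acetyl chloride, CC(Cl)=O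
Why: Acylation with an acid chloride and a hindered pyridine base at low temperature is selective for the unhindered primary allylic alcohol over the neopentyl-type secondary and the tertiary alcohol (chemoselective esterification).

**Compound list**
1 | (S)-(+)-carvone [(5S)-2-methyl-5-(prop-1-en-2-yl)cyclohex-2-en-1-one] | O=C1C[C@@H](C(C)=C)CC=C1C | starting material
2 | tert-butyl(3-iodopropoxy)dimethylsilane | ICCCO[Si](C)(C)C(C)(C)C | starting material
3 | lithium 6-methyl-3-(prop-1-en-2-yl)cyclohexa-1,5-dien-1-olate (kinetic enolate of 1; ring stereocentre unchanged) | [Li+].[O-]C1=C[C@@H](C(C)=C)CC=C1C | intermediate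
4 | (5S,6R)-6-[3-(tert-butyldimethylsilyloxy)propyl]-2-methyl-5-(prop-1-en-2-yl)cyclohex-2-en-1-one (chain trans to isopropenyl) | CC(C)(C)[Si](C)(C)OCCC[C@@H]1[C@@H](C(C)=C)CC=C(C)C1=O | intermediate
5 | lithium (5S,6R)-6-[3-(tert-butyldimethylsilyloxy)propyl]-2-methyl-5-(prop-1-en-2-yl)cyclohex-1-en-1-olate | CC(C)(C)[Si](C)(C)OCCC[C@@H]1[C@@H](C(C)=C)CCC(C)=C1[O-].[Li+] | intermediate
6 | (5S,6R)-6-[3-(tert-butyldimethylsilyloxy)propyl]-2-methyl-5-(prop-1-en-2-yl)cyclohex-1-en-1-yl trifluoromethanesulfonate | CC(C)(C)[Si](C)(C)OCCC[C@@H]1[C@@H](C(C)=C)CCC(C)=C1OS(=O)(=O)C(F)(F)F | intermediate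
7 | methyl (5S,6R)-6-[3-(tert-butyldimethylsilyloxy)propyl]-2-methyl-5-(prop-1-en-2-yl)cyclohex-1-ene-1-carboxylate | CC(C)(C)[Si](C)(C)OCCC[C@@H]1[C@@H](C(C)=C)CCC(C)=C1C(=O)OC | intermediate
8 | lithium dienolate of 7 (O-lithio O-methyl ketene acetal exocyclic at C6; ring alkene C4=C5) | CC(C)(C)[Si](C)(C)OCCC[C@@H]1[C@@H](C(C)=C)CC=C(C)C1=C([O-])OC.[Li+] | intermediate
9 | methyl (1R,5S,6R)-1-allyl-6-[3-(tert-butyldimethylsilyloxy)propyl]-2-methyl-5-(prop-1-en-2-yl)cyclohex-2-ene-1-carboxylate (allyl trans to the silyloxypropyl chain) | CC(C)(C)[Si](C)(C)OCCC[C@@H]1[C@@H](C(C)=C)CC=C(C)[C@@]1(C(=O)OC)CC=C | intermediate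
10 | [(1R,5S,6R)-1-allyl-6-[3-(tert-butyldimethylsilyloxy)propyl]-2-methyl-5-(prop-1-en-2-yl)cyclohex-2-en-1-yl]methanol | CC(C)(C)[Si](C)(C)OCCC[C@@H]1[C@@H](C(C)=C)CC=C(C)[C@@]1(CO)CC=C | intermediate
11 | [1-allyl-2,3-epoxy-2-methyl-6-[3-(tert-butyldimethylsilyloxy)propyl]-5-(prop-1-en-2-yl)cyclohexyl]methanol (oxirane oxygen cis to CH2OH) | CC(C)(C)[Si](C)(C)OCCC[C@@H]1[C@@H](C(C)=C)C[C@@H]2O[C@]2(C)[C@@]1(CO)CC=C | intermediate
12 | 2-allyl-2-(hydroxymethyl)-1-methyl-3-[3-(tert-butyldimethylsilyloxy)propyl]-4-(prop-1-en-2-yl)cyclohexan-1-ol (OH cis to CH2OH and to the silyloxypropyl chain; allyl cis to methyl; isopropenyl trans to the chain) | CC(C)(C)[Si](C)(C)OCCC[C@@H]1[C@@H](C(C)=C)CC[C@](C)(O)[C@@]1(CO)CC=C | intermediate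
13 | 1-allyl-2-hydroxy-2-methyl-6-[3-(tert-butyldimethylsilyloxy)propyl]-5-(prop-1-en-2-yl)cyclohexane-1-carbaldehyde (OH cis to CHO and to the chain) | CC(C)(C)[Si](C)(C)OCCC[C@@H]1[C@@H](C(C)=C)CC[C@](C)(O)[C@@]1(C=O)CC=C | intermediate
14 | 6-hydroxy-6-methyl-9-(prop-1-en-2-yl)-10-[3-(tert-butyldimethylsilyloxy)propyl]spiro[4.5]decan-1-one (C6 OH cis to C1 and to the C10 chain; isopropenyl trans to the chain) | CC(C)(C)[Si](C)(C)OCCC[C@@H]1[C@@H](C(C)=C)CC[C@](C)(O)[C@@]12CCCC2=O | intermediate
15 | 2-bromo-6-hydroxy-6-methyl-9-(prop-1-en-2-yl)-10-[3-(tert-butyldimethylsilyloxy)propyl]spiro[4.5]decan-1-one (both C2 epimers) | CC(C)(C)[Si](C)(C)OCCC[C@@H]1[C@@H](C(C)=C)CC[C@](C)(O)[C@@]12CCC(Br)C2=O | intermediate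
16 | 2-bromo-6-methyl-9-(prop-1-en-2-yl)-10-[3-(tert-butyldimethylsilyloxy)propyl]spiro[4.5]decane-1,6-diol (C1 OH anti to C6 OH and on the face of C10; both C2 epimers) | CC(C)(C)[Si](C)(C)OCCC[C@@H]1[C@@H](C(C)=C)CC[C@](C)(O)[C@@]12CCC(Br)[C@H]2O | intermediate
17 | 2-[2-bromo-1,6-dihydroxy-6-methyl-10-[3-(tert-butyldimethylsilyloxy)propyl]spiro[4.5]decan-9-yl]prop-2-enal | CC(C)(C)[Si](C)(C)OCCC[C@@H]1[C@@H](C(=C)C=O)CC[C@](C)(O)[C@@]12CCC(Br)[C@H]2O | intermediate
18 | (2Z)-2-[2-bromo-1,6-dihydroxy-6-methyl-10-[3-(tert-butyldimethylsilyloxy)propyl]spiro[4.5]decan-9-ylidene]propanal | CC(C)(C)[Si](C)(C)OCCC[C@@H]1/C(=C(/C)C=O)CC[C@](C)(O)[C@@]12CCC(Br)[C@H]2O | intermediate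
19 | (2Z)-2-[2-bromo-1,6-dihydroxy-10-(3-hydroxypropyl)-6-methylspiro[4.5]decan-9-ylidene]propanal | OCCC[C@@H]1/C(=C(/C)C=O)CC[C@](C)(O)[C@@]12CCC(Br)[C@H]2O | intermediate
20 | 3-[(9Z)-2-bromo-1,6-dihydroxy-6-methyl-9-(1-oxopropan-2-ylidene)spiro[4.5]decan-10-yl]propyl decanoate (ring stereocentres as in 29; both C2 epimers) | CCCCCCCCCC(=O)OCCC[C@@H]1/C(=C(/C)C=O)CC[C@](C)(O)[C@@]12CCC(Br)[C@H]2O | intermediate
21 | prop-2-yn-1-ol | C#CCO | starting material
22 | (E)-alkenylalane Me2Al–CH=C(CH3)–CH2–O–AlMe2 (methyl and aluminium cis on the alkene) | C[Al](C)OC/C(C)=C/[Al](C)C | intermediate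
23 | (2E)-2,6-dimethylhepta-2,5-dien-1-ol | OC/C(C)=C/CC=C(C)C | intermediate
24 | (2E)-2,6-dimethylhepta-2,5-dienal | O=C/C(C)=C/CC=C(C)C | intermediate
25 | (2E,4E)-4,8-dimethylnona-2,4,7-trienal | O=C/C=C/C(C)=C/CC=C(C)C | intermediate
26 | ethyl (2Z,4E,6E)-2-iodo-6,10-dimethylundeca-2,4,6,9-tetraenoate | I\C(=C/C=C/C(C)=C/CC=C(C)C)C(=O)OCC | intermediate
27 | (2Z,4E,6E)-2-iodo-6,10-dimethylundeca-2,4,6,9-tetraen-1-ol | I\C(=C/C=C/C(C)=C/CC=C(C)C)CO | intermediate
28 | 3-[(1R,2R,5S,6S,9Z,10R)-1,6-dihydroxy-2-[(2E,4E,6E)-1-hydroxy-6,10-dimethylundeca-2,4,6,9-tetraen-2-yl]-6-methyl-9-(1-oxopropan-2-ylidene)spiro[4.5]decan-10-yl]propyl decanoate | CCCCCCCCCC(=O)OCCC[C@@H]1/C(=C(/C)C=O)CC[C@](C)(O)[C@@]12CC[C@H](\C(=C/C=C/C(C)=C/CC=C(C)C)CO)[C@H]2O | intermediate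
29 | 3-[(1R,2R,5S,6S,9Z,10R)-2-[(2E,4E,6E)-1-acetoxy-6,10-dimethylundeca-2,4,6,9-tetraen-2-yl]-1,6-dihydroxy-6-methyl-9-(1-oxopropan-2-ylidene)spiro[4.5]decan-10-yl]propyl decanoate | CCCCCCCCCC(=O)OCCC[C@@H]1/C(=C(/C)C=O)CC[C@](C)(O)[C@@]12CC[C@H](\C(=C/C=C/C(C)=C/CC=C(C)C)COC(C)=O)[C@H]2O | target

**Step count**
Total: 21 steps. Longest linear sequence: 16 steps (steps 1–14, 20, 21); the side chain takes 5 steps (15–19).

**Three steps most likely to fail**

Step 4 (quaternary C6). The dienolate may alkylate at the γ-carbon or on oxygen. Facial control may also be eroded, because the isopropenyl group on C2 sits 1,3 to C6 on the face opposite the C1 chain. The fallback replaces the intermolecular alkylation by an Ireland–Claisen rearrangement and sets out from 7. LiOH in THF/MeOH/H2O gives the carboxylic acid F1, and allyl bromide with K2CO3 in DMF gives the allyl ester F2. γ-Deprotonation and silylation (LiN(i-Pr)2, Me3SiCl, THF/HMPA, −78 °C) followed by warming to 60 °C trigger the [3,3] shift, which delivers the allyl group to C6 and gives the α-allyl acid F3 after aqueous work-up. LiAlH4 reduces F3 to the alcohol, and the route is rejoined at 10.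

Step 13 (enal). The rhodium hydride may not reach the tetrasubstituted position, the formyl/methyl geometry may equilibrate to a mixture, and the secondary bromide is heated in ethanol. The fallback replaces isomerisation by a reduction/dehydrogenation relay and sets out from 17. RhCl(PPh3)3-catalysed 1,4-hydrosilylation with Et3SiH gives the triethylsilyl enol ether F4. Saegusa–Ito dehydrogenation (Pd(OAc)2, MeCN, 25 °C) then gives the conjugated enal; β-hydride loss towards the methyl group only regenerates recyclable 17. The route is rejoined at 18, and the ethanolic HCl treatment of step 13 then gives 19.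

Step 20 (the proposed new coupling). Possible failures are β-oxygen elimination or simple reduction of the C–Br bond, low trans selectivity at C9, and isomerisation or reduction of the trienyl iodide. The fallback uses known chemistry, with an alkenylzinc nucleophile and no electrolysis, and sets out from 20 and 27. Me3SiCl and imidazole convert 20 into the bis(trimethylsilyl) ether F5 and 27 into the trimethylsilyl ether F6. Iodine–lithium exchange on F6 (t-BuLi, THF, −78 °C) and transmetalation with ZnCl2·TMEDA give the alkenylzinc reagent with retention of geometry. This is coupled with F5 under the established iron-catalysed coupling of alkenylzinc reagents with secondary alkyl bromides (FeCl3 5 mol%, THF, 30 °C), with radical capture anti to the C10 silyloxy group, to give the tris(trimethylsilyl) ether F7. Citric acid in methanol removes the three silyl groups, and the route is rejoined at 28.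

Further compounds
F1 | step 4 | (5S,6R)-6-[3-(tert-butyldimethylsilyloxy)propyl]-2-methyl-5-(prop-1-en-2-yl)cyclohex-1-ene-1-carboxylic acid | CC(C)(C)[Si](C)(C)OCCC[C@@H]1[C@@H](C(C)=C)CCC(C)=C1C(O)=O
F2 | step 4 | prop-2-en-1-yl (5S,6R)-6-[3-(tert-butyldimethylsilyloxy)propyl]-2-methyl-5-(prop-1-en-2-yl)cyclohex-1-ene-1-carboxylate | CC(C)(C)[Si](C)(C)OCCC[C@@H]1[C@@H](C(C)=C)CCC(C)=C1C(=O)OCC=C
F3 | step 4 | (1R,5S,6R)-1-allyl-6-[3-(tert-butyldimethylsilyloxy)propyl]-2-methyl-5-(prop-1-en-2-yl)cyclohex-2-ene-1-carboxylic acid | CC(C)(C)[Si](C)(C)OCCC[C@@H]1[C@@H](C(C)=C)CC=C(C)[C@@]1(C(O)=O)CC=C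
F4 | step 13 | triethylsilyl enol ether of the saturated aldehyde from 17: 2-bromo-6-methyl-9-[1-(triethylsilyloxy)prop-1-en-2-yl]-10-[3-(tert-butyldimethylsilyloxy)propyl]spiro[4.5]decane-1,6-diol | CC(C)(C)[Si](C)(C)OCCC[C@@H]1[C@@H](C(C)=CO[Si](CC)(CC)CC)CC[C@](C)(O)[C@@]12CCC(Br)[C@H]2O
F5 | step 20 | bis(trimethylsilyl) ether of 20 (both hydroxyl groups silylated) | CCCCCCCCCC(=O)OCCC[C@@H]1/C(=C(/C)C=O)CC[C@](C)(O[Si](C)(C)C)[C@@]12CCC(Br)[C@H]2O[Si](C)(C)C
F6 | step 20 | trimethylsilyl ether of 27: [(2Z,4E,6E)-2-iodo-6,10-dimethylundeca-2,4,6,9-tetraenyl]oxytrimethylsilane | I\C(=C/C=C/C(C)=C/CC=C(C)C)CO[Si](C)(C)C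
F7 | step 20 | tris(trimethylsilyl) ether of 28 | CCCCCCCCCC(=O)OCCC[C@@H]1/C(=C(/C)C=O)CC[C@](C)(O[Si](C)(C)C)[C@@]12CC[C@H](\C(=C/C=C/C(C)=C/CC=C(C)C)CO[Si](C)(C)C)[C@H]2O[Si](C)(C)C
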